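**Retrosynthetic overview**

1. Target 29 ← 27 by unmasking the C15 acid; 27 ← axial C19 alcohol 25 + (R)-2-methylbutanoic acid; 25 ← 24 ← 22 by equatorial C-methylation of the C19 aldehyde enolate (sets C4) and reduction.
2. 22 ← 21 (sultam removal); 21 ← 13 + 16 in one radical cascade that forms C2–C3 (intermolecular), then C4–C5 (ring A) and C9–C10 (ring B), and releases the C8=C17 methylene.
3. Enabling feature: in ring A, C4 is a quaternary carbon α to the oxidised carbon C19, so C3–C4 can arrive as an acrylic acid unit, while C2 is a plain CH2 that can be a primary radical. C5/C10(C20) and C9/C8(C17) are the two trisubstituted alkenes of a head-to-tail isoprenoid chain, and the exocyclic C8=C17 bond is where such a chain ends on an allylsilane.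
4. 13 ← (R)-citronellic acid (source of C13) by ozonolysis and two vinyl-Grignard/Johnson–Claisen homologations; the second leaves one extra carboxyl carbon on C2, lost as CO2 when the radical is made.
5. Ring order: ring A, then ring B, both in step 11; no ring of the target exists before it.

Key step: step 11

Remark: carbons are numbered as in labdane (C1–C20; ring A = C1–C5 and C10, ring B = C5–C10; C19 is the C4 substituent cis to C20); (R)-citronellic acid, (2R)-bornane-10,2-sultam, 2-bromoallyltrimethylsilane and (R)-2-methylbutanoic acid are taken as commercial.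

**Route**

Step 1
Reactants: 1 (R)-citronellic acid
Product: 2 tert-butyl (3R)-3,7-dimethyloct-6-enoate
Conditions: Boc2O (2 equiv), DMAP (0.3 equiv), t-BuOH, 35 °C
Reagents that add atoms: di-tert-butyl dicarbonate, CC(C)(C)OC(=O)OC(=O)OC(C)(C)C
Why: Boc2O/DMAP tert-butyl esterification masks C15 in a form that should survive Grignard reagents, hydride at −78 °C and base, and the stereocentre (future C13) is not touched.

Step 2
Reactants: 2 tert-butyl (3R)-3,7-dimethyloct-6-enoate
Product: 4 tert-butyl (3R)-3-methyl-6-oxohexanoate, via ozonide 3 (not isolated)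
Conditions: O3, CH2Cl2, −78 °C; then PPh3, −78 °C to 25 °C
Reagents that add atoms: ozone, [O-][O+]=O
Why: Ozonolysis with reductive work-up (Criegee mechanism) cleaves the only alkene and should give the aldehyde whose carbonyl carbon becomes C9.

Step 3
Reactants: 4 tert-butyl (3R)-3-methyl-6-oxohexanoate
Product: 5 tert-butyl (3R)-6-hydroxy-3-methyl-7-[(trimethylsilyl)methyl]oct-7-enoate (both C6 epimers)
Conditions: 2-bromoallyltrimethylsilane, Mg, THF, 25 °C; then 4, THF, −78 °C; aq. NH4Cl
Reagents that add atoms: [3-(trimethylsilyl)prop-1-en-2-yl]magnesium bromide, C=C([Mg]Br)C[Si](C)(C)C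
Why: Grignard 1,2-addition to the aldehyde, far faster than attack on the tert-butyl ester at −78 °C, brings C8, C7 and the silylmethyl group (future C17); the carbinol configuration is irrelevant because step 4 consumes it.

Step 4
Reactants: 5 tert-butyl (3R)-6-hydroxy-3-methyl-7-[(trimethylsilyl)methyl]oct-7-enoate
Product: 7 1-tert-butyl 10-ethyl (3R,6Z)-3-methyl-7-[(trimethylsilyl)methyl]dec-6-enedioate, via ketene acetal 6 (not isolated)
Conditions: MeC(OEt)3 (6 equiv), pivalic acid (5 mol%), 135 °C, EtOH distilled off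
Reagents that add atoms: triethyl orthoacetate, CC(OCC)(OCC)OCC
Why: Johnson–Claisen rearrangement through a chair transition state with the C9 substituent equatorial should give the trisubstituted alkene with C7 trans to C11 (6Z by the CIP rules only because of silicon), and the weak acid catalyst should not protodesilylate the allylsilane.

Step 5
Reactants: 7 1-tert-butyl 10-ethyl (3R,6Z)-3-methyl-7-[(trimethylsilyl)methyl]dec-6-enedioate
Product: 8 tert-butyl (3R,6Z)-3-methyl-10-oxo-7-[(trimethylsilyl)methyl]dec-6-enoate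
Conditions: i-Bu2AlH (1.05 equiv), toluene, −78 °C; aq. potassium sodium tartrate
Reagents that add atoms: none
Why: Partial reduction of the unhindered ethyl ester to the aldehyde at −78 °C is standard, and the tert-butyl ester reacts much more slowly.

Step 6
Reactants: 8 tert-butyl (3R,6Z)-3-methyl-10-oxo-7-[(trimethylsilyl)methyl]dec-6-enoate
Product: 9 tert-butyl (3R,6Z)-10-hydroxy-3,11-dimethyl-7-[(trimethylsilyl)methyl]dodeca-6,11-dienoate (both C10 epimers)
Conditions: isopropenylMgBr (1.1 equiv), THF, −78 °C; aq. NH4Cl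
Reagents that add atoms: isopropenylmagnesium bromide, CC(=C)[Mg]Br
Why: Grignard 1,2-addition to the aldehyde brings C10, C1 and the C20 methyl group; the carbinol configuration is again consumed in the next step.

Step 7
Reactants: 9 tert-butyl (3R,6Z)-10-hydroxy-3,11-dimethyl-7-[(trimethylsilyl)methyl]dodeca-6,11-dienoate
Product: 11 1-tert-butyl 14-ethyl (3R,6Z,10E)-3,11-dimethyl-7-[(trimethylsilyl)methyl]tetradeca-6,10-dienedioate, via ketene acetal 10 (not isolated)
Conditions: MeC(OEt)3 (6 equiv), pivalic acid (5 mol%), 135 °C, EtOH distilled off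
Reagents that add atoms: triethyl orthoacetate, CC(OCC)(OCC)OCC
Why: A second Johnson–Claisen rearrangement (chair transition state, chain equatorial) should give the (E)-C5=C10 alkene and place on C2 one extra carboxyl carbon that serves as a traceless radical precursor.

Step 8
Reactants: 11 1-tert-butyl 14-ethyl (3R,6Z,10E)-3,11-dimethyl-7-[(trimethylsilyl)methyl]tetradeca-6,10-dienedioate
Product: 12 (4E,8Z,12R)-14-tert-butoxy-4,12-dimethyl-14-oxo-8-[(trimethylsilyl)methyl]tetradeca-4,8-dienoic acid
Conditions: LiOH·H2O (1.5 equiv), THF/MeOH/H2O, 0 to 25 °C; then 0.5 M HCl to pH 4, 0 °C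
Reagents that add atoms: lithium hydroxide, [Li+].[OH-]
Why: Saponification should be selective for the unhindered ethyl ester because tert-butyl esters resist hydroxide.

Step 9
Reactants: 12 (4E,8Z,12R)-14-tert-butoxy-4,12-dimethyl-14-oxo-8-[(trimethylsilyl)methyl]tetradeca-4,8-dienoic acid
Product: 13 14-tert-butyl 1-(1,3-dioxoisoindolin-2-yl) (4E,8Z,12R)-4,12-dimethyl-8-[(trimethylsilyl)methyl]tetradeca-4,8-dienedioate
Conditions: N-hydroxyphthalimide (1.1 equiv), DIC (1.1 equiv), DMAP (5 mol%), CH2Cl2, 25 °C
Reagents that add atoms: N-hydroxyphthalimide, ON1C(=O)c2ccccc2C1=O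
Why: Carbodiimide coupling (Steglich-type esterification) gives the redox-active ester under neutral conditions that leave the allylsilane and the tert-butyl ester alone.

Step 10
Reactants: 14 (2R)-bornane-10,2-sultam
Product: 16 N-acryloyl-(2R)-bornane-10,2-sultam, via sodium sultamide 15 (not isolated)
Conditions: NaH (1.1 equiv), toluene, 0 to 25 °C; then acryloyl chloride (1.2 equiv), 0 to 25 °C
Reagents that add atoms: acryloyl chloride, C=CC(=O)Cl
Why: N-Acylation of the sodium salt of the sultam is the standard preparation of N-enoyl sultams.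

Step 11
Reactants: 13 14-tert-butyl 1-(1,3-dioxoisoindolin-2-yl) (4E,8Z,12R)-4,12-dimethyl-8-[(trimethylsilyl)methyl]tetradeca-4,8-dienedioate; 16 N-acryloyl-(2R)-bornane-10,2-sultam
Product: 21 tert-butyl (4S,5R,9R,10R,13R)-19-[(2R)-bornane-10,2-sultam-N-yl]-19-oxo-18-norlabd-8(17)-en-15-oate, via primary alkyl radical 17 (not isolated), via α-acyl radical 18 (not isolated), via monocyclic tertiary radical 19 (not isolated), via β-silyl tertiary radical 20 (not isolated)
Conditions: 16 (1.5 equiv), Ir(ppy)3 (1 mol%), Cu(OAc)2 (5 mol%), MeCN/PhCF3 (1:1), 0.05 M, blue LEDs (450 nm), 25 °C, degassed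
Reagents that add atoms: none
Why: Proposed new method: the photoexcited iridium complex (trivalent iridium) transfers an electron to 13, which loses CO2 and phthalimide anion to give the nucleophilic primary radical 17 (future C2); 17 adds to the unsubstituted terminus of the electron-poor acrylamide 16 (C2–C3 bond), the electrophilic α-acyl radical 18 closes ring A by 6-endo-trig attack on C5 (C4–C5 bond), the tertiary C10 radical 19 closes ring B by 6-endo-trig attack on C9, and the tertiary β-silyl C8 radical 20 is oxidised by Cu(OAc)2 (divalent copper) and loses the trimethylsilyl group to leave the C8=C17 alkene regiospecifically, the monovalent copper being re-oxidised by the oxidised photocatalyst, so that no stoichiometric oxidant or reductant is needed. The closest known reaction types are the decarboxylative Giese addition of N-hydroxyphthalimide esters, radical polyene bicyclisations started by α-carbonyl radicals, allylsilane-terminated polyene cyclisations together with oxidative radical allylation by allylsilanes, and sultam-controlled radical annulations; their merger into one cascade is new. C5, C10 and C9 are set by the chair–chair transition state: anti addition across the (E)-C5=C10 bond gives the trans ring fusion, and the geometry of the C8=C9 bond (C7 trans to C11) places the C9 side chain equatorial, cis to C20. The absolute sense is set at C4 by the (2R)-sultam, whose Z radical (carbonyl anti to the sulfonyl group) is taken to be shielded on its Si face by the pseudo-axial sulfonyl oxygen, so that C5 bonds to the Re face with the acyl group equatorial; the C4 centre itself is re-set in step 13. The step needs addition of 17 to 16 before capture by copper (excess 16 and a low copper loading), 6-endo rather than 5-exo closure (attack at the CH terminus of each trisubstituted alkene gives a tertiary radical, whereas 5-exo would join two fully substituted carbons), cyclisation before a second addition to 16 (dilution, only a modest excess of 16, and fast oxidation of the electron-rich β-silyl radical), and facial control (the auxiliary).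

Step 12
Reactants: 21 tert-butyl (4S,5R,9R,10R,13R)-19-[(2R)-bornane-10,2-sultam-N-yl]-19-oxo-18-norlabd-8(17)-en-15-oate
Product: 22 tert-butyl (4S,5R,9R,10R,13R)-19-oxo-18-norlabd-8(17)-en-15-oate (C4 formyl equatorial)
Conditions: i-Bu2AlH (1.2 equiv), CH2Cl2, −78 °C; aq. potassium sodium tartrate
Reagents that add atoms: none
Why: Reductive cleavage of N-acylsultams to aldehydes is known; hydride should add once to the activated N-acylsulfonamide carbonyl faster than to the tert-butyl ester, the sultam being released only on work-up, and any epimerisation at C4 is harmless because step 13 re-sets it.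

Step 13
Reactants: 22 tert-butyl (4S,5R,9R,10R,13R)-19-oxo-18-norlabd-8(17)-en-15-oate
Product: 24 tert-butyl (4R,5S,9R,10S,13R)-19-oxolabd-8(17)-en-15-oate (formyl axial), via potassium enolate 23 (not isolated)
Conditions: KOt-Bu (1.3 equiv), THF, −20 °C; then MeI (5 equiv), −20 to 0 °C
Reagents that add atoms: iodomethane, CI
Why: C-Methylation of the potassium enolate of an α-branched aldehyde; iodomethane should approach the exocyclic enolate from the equatorial face, away from the axial C20 methyl group, so that the new methyl is equatorial and C19 ends axial and cis to C20 (4R), while the far less acidic tert-butyl ester is not enolised.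

Step 14
Reactants: 24 tert-butyl (4R,5S,9R,10S,13R)-19-oxolabd-8(17)-en-15-oate
Product: 25 tert-butyl (4R,5S,9R,10S,13R)-19-hydroxylabd-8(17)-en-15-oate
Conditions: NaBH4 (1.5 equiv), MeOH, 0 to 25 °C
Reagents that add atoms: none
Why: Borohydride reduces the neopentyl aldehyde and leaves the tert-butyl ester and the alkene untouched.

Step 15
Reactants: 25 tert-butyl (4R,5S,9R,10S,13R)-19-hydroxylabd-8(17)-en-15-oate; 26 (R)-2-methylbutanoic acid
Product: 27 tert-butyl (4R,5S,9R,10S,13R)-19-[(2R)-2-methylbutanoyloxy]labd-8(17)-en-15-oate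
Conditions: 26 (3 equiv), DIC (3 equiv), DMAP (0.5 equiv), CH2Cl2, 0 to 25 °C
Reagents that add atoms: none
Why: Steglich esterification acylates the hindered primary alcohol under neutral conditions that should not enolise the α-stereocentre of the acid.

Step 16
Reactants: 27 tert-butyl (4R,5S,9R,10S,13R)-19-[(2R)-2-methylbutanoyloxy]labd-8(17)-en-15-oate
Product: 29 (4R,5S,9R,10S,13R)-19-[(2R)-2-methylbutanoyloxy]labd-8(17)-en-15-oic acid (CNP0365997.1), via trimethylsilyl ester 28 (not isolated)
Conditions: TMSOTf (3 equiv), 2,6-lutidine (4.5 equiv), CH2Cl2, 0 °C; then aq. NaH2PO4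
Reagents that add atoms: none
Why: Buffered silyl triflate cleavage of the tert-butyl ester (loss of isobutene, then hydrolysis of the silyl ester on work-up) avoids protic acid, so the acid-sensitive exocyclic alkene and the C19 ester should survive.

**Compound list**

1 | (R)-citronellic acid, (3R)-3,7-dimethyloct-6-enoic acid | CC(C)=CCC[C@@H](C)CC(=O)O | starting material
2 | tert-butyl (3R)-3,7-dimethyloct-6-enoate | CC(C)=CCC[C@@H](C)CC(=O)OC(C)(C)C | intermediate
3 | ozonide (1,2,4-trioxolane) of 2 | CC1(C)OOC(CC[C@@H](C)CC(=O)OC(C)(C)C)O1 | intermediate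
4 | tert-butyl (3R)-3-methyl-6-oxohexanoate | O=CCC[C@@H](C)CC(=O)OC(C)(C)C | intermediate
5 | tert-butyl (3R)-6-hydroxy-3-methyl-7-[(trimethylsilyl)methyl]oct-7-enoate | C=C(C[Si](C)(C)C)C(O)CC[C@@H](C)CC(=O)OC(C)(C)C | intermediate
6 | mixed ketene acetal of 5 (O-(1-ethoxyvinyl) ether) | C=C(C[Si](C)(C)C)C(OC(=C)OCC)CC[C@@H](C)CC(=O)OC(C)(C)C | intermediate
7 | 1-tert-butyl 10-ethyl (3R,6Z)-3-methyl-7-[(trimethylsilyl)methyl]dec-6-enedioate | CCOC(=O)CC/C(C[Si](C)(C)C)=C/CC[C@@H](C)CC(=O)OC(C)(C)C | intermediate
8 | tert-butyl (3R,6Z)-3-methyl-10-oxo-7-[(trimethylsilyl)methyl]dec-6-enoate | O=CCC/C(C[Si](C)(C)C)=C/CC[C@@H](C)CC(=O)OC(C)(C)C | intermediate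
9 | tert-butyl (3R,6Z)-10-hydroxy-3,11-dimethyl-7-[(trimethylsilyl)methyl]dodeca-6,11-dienoate | C=C(C)C(O)CC/C(C[Si](C)(C)C)=C/CC[C@@H](C)CC(=O)OC(C)(C)C | intermediate
10 | mixed ketene acetal of 9 (O-(1-ethoxyvinyl) ether) | C=C(C)C(OC(=C)OCC)CC/C(C[Si](C)(C)C)=C/CC[C@@H](C)CC(=O)OC(C)(C)C | intermediate
11 | 1-tert-butyl 14-ethyl (3R,6Z,10E)-3,11-dimethyl-7-[(trimethylsilyl)methyl]tetradeca-6,10-dienedioate | CCOC(=O)CC/C(C)=C/CC/C(C[Si](C)(C)C)=C/CC[C@@H](C)CC(=O)OC(C)(C)C | intermediate
12 | (4E,8Z,12R)-14-tert-butoxy-4,12-dimethyl-14-oxo-8-[(trimethylsilyl)methyl]tetradeca-4,8-dienoic acid | OC(=O)CC/C(C)=C/CC/C(C[Si](C)(C)C)=C/CC[C@@H](C)CC(=O)OC(C)(C)C | intermediate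
13 | 14-tert-butyl 1-(1,3-dioxoisoindolin-2-yl) (4E,8Z,12R)-4,12-dimethyl-8-[(trimethylsilyl)methyl]tetradeca-4,8-dienedioate | O=C(CC/C(C)=C/CC/C(C[Si](C)(C)C)=C/CC[C@@H](C)CC(=O)OC(C)(C)C)ON1C(=O)c2ccccc2C1=O | intermediate
14 | (2R)-bornane-10,2-sultam (camphorsultam) | CC1(C)[C@@H]2CC[C@]13CS(=O)(=O)N[C@@H]3C2 | starting material
15 | sodium salt of 14 | CC1(C)[C@@H]2CC[C@]13CS(=O)(=O)[N-][C@@H]3C2.[Na+] | intermediate
16 | N-acryloyl-(2R)-bornane-10,2-sultam | CC1(C)[C@@H]2CC[C@]13CS(=O)(=O)N(C(=O)C=C)[C@@H]3C2 | intermediate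
17 | primary alkyl radical from 13 (radical at C2) | [CH2]C/C(C)=C/CC/C(C[Si](C)(C)C)=C/CC[C@@H](C)CC(=O)OC(C)(C)C | intermediate
18 | α-acyl radical, adduct of 17 to 16 (radical at C4) | O=C([CH]CCC/C(C)=C/CC/C(C[Si](C)(C)C)=C/CC[C@@H](C)CC(=O)OC(C)(C)C)N1[C@@H]2C[C@H]3CC[C@]2(CS1(=O)=O)C3(C)C | intermediate
19 | monocyclic tertiary radical (ring A closed, radical at C10; 4S,5S) | O=C(N2[C@@H]3C[C@H]4CC[C@]3(CS2(=O)=O)C4(C)C)[C@H]1CCC[C](C)[C@@H]1CC/C(C[Si](C)(C)C)=C/CC[C@@H](C)CC(=O)OC(C)(C)C | intermediate
20 | bicyclic β-silyl tertiary radical (rings A and B closed, radical at C8) | C[Si](C)(C)C[C]1CC[C@@H]2[C@@H](C(=O)N3[C@@H]4C[C@H]5CC[C@]4(CS3(=O)=O)C5(C)C)CCC[C@@]2(C)[C@@H]1CC[C@@H](C)CC(=O)OC(C)(C)C | intermediate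
21 | tert-butyl (4S,5R,9R,10R,13R)-19-[(2R)-bornane-10,2-sultam-N-yl]-19-oxo-18-norlabd-8(17)-en-15-oate (trans-decalin, acyl group equatorial) | C=C1CC[C@@H]2[C@@H](C(=O)N3[C@@H]4C[C@H]5CC[C@]4(CS3(=O)=O)C5(C)C)CCC[C@@]2(C)[C@@H]1CC[C@@H](C)CC(=O)OC(C)(C)C | intermediate
22 | tert-butyl (4S,5R,9R,10R,13R)-19-oxo-18-norlabd-8(17)-en-15-oate | C=C1CC[C@@H]2[C@@H](C=O)CCC[C@@]2(C)[C@@H]1CC[C@@H](C)CC(=O)OC(C)(C)C | intermediate
23 | potassium enolate of 22 (C4=C19) | C=C1CC[C@@H]2C(=C[O-])CCC[C@@]2(C)[C@@H]1CC[C@@H](C)CC(=O)OC(C)(C)C.[K+] | intermediate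
24 | tert-butyl (4R,5S,9R,10S,13R)-19-oxolabd-8(17)-en-15-oate | C=C1CC[C@@H]2[C@](C)(C=O)CCC[C@@]2(C)[C@@H]1CC[C@@H](C)CC(=O)OC(C)(C)C | intermediate
25 | tert-butyl (4R,5S,9R,10S,13R)-19-hydroxylabd-8(17)-en-15-oate | C=C1CC[C@@H]2[C@](C)(CO)CCC[C@@]2(C)[C@@H]1CC[C@@H](C)CC(=O)OC(C)(C)C | intermediate
26 | (R)-2-methylbutanoic acid | CC[C@@H](C)C(=O)O | starting material
27 | tert-butyl (4R,5S,9R,10S,13R)-19-[(2R)-2-methylbutanoyloxy]labd-8(17)-en-15-oate | C=C1CC[C@@H]2[C@](C)(COC(=O)[C@H](C)CC)CCC[C@@]2(C)[C@@H]1CC[C@@H](C)CC(=O)OC(C)(C)C | intermediate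
28 | trimethylsilyl (4R,5S,9R,10S,13R)-19-[(2R)-2-methylbutanoyloxy]labd-8(17)-en-15-oate | C=C1CC[C@@H]2[C@](C)(COC(=O)[C@H](C)CC)CCC[C@@]2(C)[C@@H]1CC[C@@H](C)CC(=O)O[Si](C)(C)C | intermediate
29 | (4R,5S,9R,10S,13R)-19-[(2R)-2-methylbutanoyloxy]labd-8(17)-en-15-oic acid (CNP0365997.1) | C=C1CC[C@@H]2[C@](C)(COC(=O)[C@H](C)CC)CCC[C@@]2(C)[C@@H]1CC[C@@H](C)CC(=O)O | target

**Step count**

Total: 16 steps. Longest linear sequence: 15 steps (steps 1–9 and 11–16); step 10 is a one-step branch.

**Steps most likely to fail**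

Step 11 (proposed new method). The primary radical may be oxidised by copper before it adds to 16. The later nucleophilic tertiary radicals may add to a second molecule of 16 instead of cyclising or being oxidised. The α-acyl radical may oligomerise. Facial discrimination by the sultam may be insufficient, which would show up as a diastereomer because C13 is fixed. Fallback from 13, dividing the cascade into known operations: nickel-catalysed reductive decarboxylative conjugate addition of 13 to methyl acrylate (Ni(ClO4)2·6H2O, Zn, LiCl, MeCN) should give 1-tert-butyl 16-methyl (3R,6Z,10E)-3,11-dimethyl-7-[(trimethylsilyl)methyl]hexadeca-6,10-dienedioate F1. Reduction with i-Bu2AlH at −78 °C should give tert-butyl (3R,6Z,10E)-3,11-dimethyl-16-oxo-7-[(trimethylsilyl)methyl]hexadeca-6,10-dienoate F2. F2 would then be cyclised by organo-SOMO catalysis ((2R,5R)-5-benzyl-2-tert-butyl-3-methylimidazolidin-4-one trifluoroacetate, Cu(OTf)2, NaO2CCF3, i-PrCN/DME). The enamine radical cation should be attacked on the face left open by the benzyl group, and the cascade should end on the allylsilane with loss of silicon. This rejoins the route at aldehyde 22.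

Step 13. The hindered enolate may be methylated on oxygen, iodomethane may approach from the axial face, or enolisation may be slow enough for base-mediated side reactions to compete. Fallback from 22, a cyclopropanation/ring-opening α-methylation that needs no strong base: TBSOTf/Et3N should give the silyl enol ether, tert-butyl (13R)-19-(tert-butyldimethylsilyloxy)-18-norlabda-4(19),8(17)-dien-15-oate F3. Simmons–Smith cyclopropanation (Et2Zn, CH2I2, 0 °C) should take place at the electron-rich enol ether rather than at the C8=C17 alkene and from the equatorial face, giving the spiro siloxycyclopropane F4. Fluoride-induced ring opening (TBAF, AcOH) should cleave the bond between C19 and the new CH2, turning it into the equatorial methyl group. This rejoins the route at 24.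

Step 12. Reduction may run on to the alcohol, may stall at the hindered acyl group, or may touch the tert-butyl ester. Fallback from 21: exhaustive reduction then re-oxidation. LiBH4 (THF, 0 °C) should cleave the acylsultam to the primary alcohol, tert-butyl (4S,5R,9R,10R,13R)-19-hydroxy-18-norlabd-8(17)-en-15-oate F5, without touching the tert-butyl ester, and Dess–Martin periodinane should return 22.

Further compounds
F1 | step 11 | 1-tert-butyl 16-methyl (3R,6Z,10E)-3,11-dimethyl-7-[(trimethylsilyl)methyl]hexadeca-6,10-dienedioate | COC(=O)CCCC/C(C)=C/CC/C(C[Si](C)(C)C)=C/CC[C@@H](C)CC(=O)OC(C)(C)C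
F2 | step 11 | tert-butyl (3R,6Z,10E)-3,11-dimethyl-16-oxo-7-[(trimethylsilyl)methyl]hexadeca-6,10-dienoate | O=CCCCC/C(C)=C/CC/C(C[Si](C)(C)C)=C/CC[C@@H](C)CC(=O)OC(C)(C)C
F3 | step 13 | tert-butyl (13R)-19-(tert-butyldimethylsilyloxy)-18-norlabda-4(19),8(17)-dien-15-oate | C=C1CC[C@@H]2C(=CO[Si](C)(C)C(C)(C)C)CCC[C@@]2(C)[C@@H]1CC[C@@H](C)CC(=O)OC(C)(C)C
F4 | step 13 | spiro siloxycyclopropane from F3 (C4 spiro centre, new CH2 on the equatorial face, C19 bearing OTBS) | C=C1CC[C@@H]2[C@@]3(CC3O[Si](C)(C)C(C)(C)C)CCC[C@@]2(C)[C@@H]1CC[C@@H](C)CC(=O)OC(C)(C)C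
F5 | step 12 | tert-butyl (4S,5R,9R,10R,13R)-19-hydroxy-18-norlabd-8(17)-en-15-oate | C=C1CC[C@@H]2[C@@H](CO)CCC[C@@]2(C)[C@@H]1CC[C@@H](C)CC(=O)OC(C)(C)C
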